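**Plan**

1. Retrosynthesis: remove 14 benzyl and 2 acetyl groups, then cut both C4–C8 interflavan bonds (top C4–middle C8 first, then middle C4–bottom C8), each into a 4-alkoxyflavan electrophile and a flavan nucleophile. The catechin unit is chiral pool; both gallocatechin units are one de novo compound.
2. In that gallocatechin unit, ring C is cut at C2–C3 (enol ether–olefin ring-closing metathesis), then at the exocyclic methylene (ester methylenation), the O1–C2 acyl bond (esterification) and C4–C4a (Claisen rearrangement).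
3. Enabling feature: O1 is a phenolic oxygen of phloroglucinol ring A and C2 carries only pyrogallol ring B, so O1–C2–ring B can arrive as an aryl benzoate and C4–C3 as an ortho-allyl group. The ester carbonyl oxygen and the terminal CH2 are helpers, lost as titanium oxide and ethylene.
4. Forward: ring A phenol → allyl ether → Claisen → aroylation → methylenation → RCM closes ring C as the 2-aryl-4H-chromene (C2=C3) → hydroboration → C4 activation → coupling to the bottom unit → coupling of the catechin electrophile → deprotection.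
5. Stereochemistry: C2/C3 of both gallocatechin units come from syn hydroboration of the C2=C3 enol ether with a chiral borane (trans, 2R,3S). Each C4 comes from attack of C8 on the planar C4 cation anti to the 3-acetoxy group (4α, 3,4-trans). Catechin C2/C3 come from (+)-catechin.

Key step: step 5

Remark: the structure is read with all three units (2R,3S) and 2,3-trans, both interflavan bonds 3,4-trans; "4α" means the face of ring C opposite the 3-hydroxyl in these units.

**Route**

Step 1
Reactants: 1 3,5-bis(benzyloxy)phenol; 2 allyl bromide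
Product: 3 allyl 3,5-bis(benzyloxy)phenyl ether
Conditions: K2CO3, acetone, reflux
Reagents that add atoms: none
Why: Williamson ether synthesis (SN2 of the phenoxide on allyl bromide) under carbonate conditions should favour O- over C-allylation of this electron-rich phenol.

Step 2
Reactants: 3 allyl 3,5-bis(benzyloxy)phenyl ether
Product: 4 2-allyl-3,5-bis(benzyloxy)phenol
Conditions: N,N-diethylaniline, 190 °C, argon
Reagents that add atoms: none
Why: Aromatic Claisen rearrangement ([3,3]-sigmatropic shift, then tautomerization) delivers the allyl group only ortho to the oxygen that becomes O1, the two ortho positions being equivalent, so C4 and C3 are placed next to O1 and not between the two benzyloxy groups.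

Step 3
Reactants: 4 2-allyl-3,5-bis(benzyloxy)phenol; 5 3,4,5-tris(benzyloxy)benzoic acid
Product: 6 2-allyl-3,5-bis(benzyloxy)phenyl 3,4,5-tris(benzyloxy)benzoate
Conditions: DCC, DMAP (cat.), CH2Cl2, 0 °C to rt
Reagents that add atoms: none
Why: Steglich esterification (carbodiimide activation with DMAP acyl transfer) should acylate the moderately hindered phenol and so attach ring B and C2, at the ester oxidation level, to O1.

Step 4
Reactants: 6 2-allyl-3,5-bis(benzyloxy)phenyl 3,4,5-tris(benzyloxy)benzoate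
Product: 7 2-allyl-3,5-bis(benzyloxy)phenyl 1-[3,4,5-tris(benzyloxy)phenyl]ethenyl ether
Conditions: Cp2TiMe2 (2.5 equiv), toluene, 70 °C, dark; filtration through basic alumina
Reagents that add atoms: dimethyltitanocene, [CH3-].[CH3-].[Ti+4].c1cc[cH-]c1.c1cc[cH-]c1 (supplies the =CH2 carbon)
Why: Petasis methylenation (thermally formed Cp2Ti=CH2, [2+2] with the ester carbonyl, cycloreversion to titanocene oxide) converts aryl benzoates into 1-aryloxy-1-arylethenes, and the non-acidic reagent should spare the benzyl ethers and the acid-labile enol ether.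

Step 5
Reactants: 7 2-allyl-3,5-bis(benzyloxy)phenyl 1-[3,4,5-tris(benzyloxy)phenyl]ethenyl ether
Product: 8 5,7-bis(benzyloxy)-2-[3,4,5-tris(benzyloxy)phenyl]-4H-chromene
Conditions: second-generation Grubbs catalyst RuCl2(=CHPh)(PCy3)(H2IMes) (5 mol%), 1,4-benzoquinone (10 mol%), degassed toluene, 70 °C
Reagents that add atoms: none
Why: Ring-closing enol ether–olefin metathesis: the ruthenium benzylidene loads on the unhindered allyl terminus, the new alkylidene undergoes intramolecular [2+2] cycloaddition with the 1,1-disubstituted enol ether, and cycloreversion expels ethylene to form the C2=C3 bond. The closest known reaction type is the RCM of olefinic enol ethers obtained by titanium methylenation of olefinic esters, which includes 2-allylphenyl esters leading to 2-substituted 4H-chromenes. Ring C closes as a six-membered ring in which both olefin carbons (C2 and C3) become ring atoms. No stereocenter is formed; the step fixes the double bond at C2=C3, which is what the following hydroboration needs to put oxygen on C3 and hydrogen on C2. The selectivity required is cyclization ahead of allyl-to-propenyl isomerization (which would end in a 2-arylbenzofuran) and ahead of dimerization; benzoquinone should suppress ruthenium hydride, and the ortho placement of both olefins on ring A favours ring closure.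

Step 6
Reactants: 8 5,7-bis(benzyloxy)-2-[3,4,5-tris(benzyloxy)phenyl]-4H-chromene
Product: 10 (2R,3S)-5,7-bis(benzyloxy)-2-[3,4,5-tris(benzyloxy)phenyl]chroman-3-ol (penta-O-benzylgallocatechin), via chroman-3-yl(isopinocampheyl)borane 9 (not isolated)
Conditions: monoisopinocampheylborane from (+)-α-pinene, THF, −25 °C; then NaOH, 30% H2O2, 0 °C to rt; recrystallization
Reagents that add atoms: hydrogen peroxide, OO (oxygen of the 3-hydroxyl); monoisopinocampheylborane, C[C@H]1[C@H](B)C[C@@H]2C[C@H]1C2(C)C (boron and isopinocampheyl group of intermediate 9)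
Why: Brown asymmetric hydroboration–oxidation: boron should add to C3 (β to the enol ether oxygen) and hydrogen to C2 in a syn four-centre addition on the face selected by the isopinocampheyl group, and oxidation with retention then gives the 2-aryl and 3-hydroxyl groups trans; the (2R,3S) sense is assigned by analogy with 1-phenylcyclohexene, which this borane antipode converts into the (1S,2R)-trans alcohol, and the reagent from (−)-α-pinene would be used if the sense proved reversed on this enol ether.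

Step 7
Reactants: 10 (2R,3S)-5,7-bis(benzyloxy)-2-[3,4,5-tris(benzyloxy)phenyl]chroman-3-ol
Product: 11 (2R,3S,4S)-5,7-bis(benzyloxy)-4-(2-ethoxyethoxy)-2-[3,4,5-tris(benzyloxy)phenyl]chroman-3-ol
Conditions: DDQ (2 equiv), 2-ethoxyethanol, CH2Cl2, rt
Reagents that add atoms: 2-ethoxyethanol, CCOCCO
Why: Benzylic oxidative etherification: DDQ abstracts hydride from C4, which is activated by the 5,7-dioxygenated ring A, and the alcohol traps the cation; the new C4 centre (alkoxy cis to the 3-hydroxyl) is planarized again in step 9, so its configuration is immaterial.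

Step 8
Reactants: 11 (2R,3S,4S)-5,7-bis(benzyloxy)-4-(2-ethoxyethoxy)-2-[3,4,5-tris(benzyloxy)phenyl]chroman-3-ol
Product: 12 (2R,3S,4S)-3-acetoxy-5,7-bis(benzyloxy)-4-(2-ethoxyethoxy)-2-[3,4,5-tris(benzyloxy)phenyl]chroman
Conditions: Ac2O, pyridine, DMAP (cat.), rt
Reagents that add atoms: acetic anhydride, CC(=O)OC(C)=O
Why: DMAP-catalysed acetylation of the secondary 3-hydroxyl installs the group that shields the β-face of the later C4 cation.

Step 9
Reactants: 12 (2R,3S,4S)-3-acetoxy-5,7-bis(benzyloxy)-4-(2-ethoxyethoxy)-2-[3,4,5-tris(benzyloxy)phenyl]chroman; 10 (2R,3S)-5,7-bis(benzyloxy)-2-[3,4,5-tris(benzyloxy)phenyl]chroman-3-ol (3 equiv, excess recovered)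
Product: 13 3-O-acetyl-penta-O-benzylgallocatechin-(4α→8)-penta-O-benzylgallocatechin
Conditions: TMSOTf (0.5 equiv), CH2Cl2, −78 °C; Et3N quench
Reagents that add atoms: none
Why: Lewis acid ionization of the 4-alkoxy group gives the ring-A-stabilized C4 cation, which C8 of the nucleophile (the most reactive A-ring position) should attack in a Friedel–Crafts alkylation from the face opposite the 3-acetoxy group, setting the middle-unit C4 as 4α (3,4-trans).

Step 10
Reactants: 14 (+)-catechin
Product: 15 (2R,3S)-5,7-bis(benzyloxy)-2-[3,4-bis(benzyloxy)phenyl]chroman-3-ol (tetra-O-benzylcatechin)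
Conditions: BnBr (4.4 equiv), K2CO3, DMF, 0 °C to rt
Reagents that add atoms: benzyl bromide, BrCc1ccccc1
Why: Williamson benzylation of the four phenolic hydroxyls under carbonate conditions should leave the secondary 3-hydroxyl free and avoid epimerization at C2.

Step 11
Reactants: 15 (2R,3S)-5,7-bis(benzyloxy)-2-[3,4-bis(benzyloxy)phenyl]chroman-3-ol
Product: 16 (2R,3S,4S)-5,7-bis(benzyloxy)-2-[3,4-bis(benzyloxy)phenyl]-4-(2-ethoxyethoxy)chroman-3-ol
Conditions: DDQ (2 equiv), 2-ethoxyethanol, CH2Cl2, rt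
Reagents that add atoms: 2-ethoxyethanol, CCOCCO
Why: The same DDQ benzylic oxidative etherification at C4 as in step 7, a standard activation of benzylated flavan-3-ols.

Step 12
Reactants: 16 (2R,3S,4S)-5,7-bis(benzyloxy)-2-[3,4-bis(benzyloxy)phenyl]-4-(2-ethoxyethoxy)chroman-3-ol
Product: 17 (2R,3S,4S)-3-acetoxy-5,7-bis(benzyloxy)-2-[3,4-bis(benzyloxy)phenyl]-4-(2-ethoxyethoxy)chroman
Conditions: Ac2O, pyridine, DMAP (cat.), rt
Reagents that add atoms: acetic anhydride, CC(=O)OC(C)=O
Why: DMAP-catalysed acetylation of the 3-hydroxyl, as in step 8, provides the face-shielding group for the second coupling.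

Step 13
Reactants: 17 (2R,3S,4S)-3-acetoxy-5,7-bis(benzyloxy)-2-[3,4-bis(benzyloxy)phenyl]-4-(2-ethoxyethoxy)chroman; 13 3-O-acetyl-penta-O-benzylgallocatechin-(4α→8)-penta-O-benzylgallocatechin (2 equiv, excess recovered)
Product: 18 protected trimer
Conditions: TMSOTf (0.5 equiv), CH2Cl2, −78 °C; Et3N quench
Reagents that add atoms: none
Why: The same cationic Friedel–Crafts coupling, in which the only free C8 of the dimer (that of its upper unit) should react in preference to the two C6 positions, and attack anti to the 3-acetoxy group of the catechin cation sets the top-unit C4 as 4α (3,4-trans).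

Step 14
Reactants: 18 protected trimer
Product: 19 benzylated trimer
Conditions: n-Bu4NOH (aq.), THF, rt
Reagents that add atoms: none
Why: Hydroxide-mediated ester hydrolysis removes both acetates, and with every phenol benzylated no quinone methide pathway for C2 epimerization is open.

Step 15
Reactants: 19 benzylated trimer
Product: 20 CNP0188605.2
Conditions: H2 (1 atm), Pd(OH)2/C, THF–MeOH–H2O, rt; filtration and lyophilization under argon
Reagents that add atoms: none
Why: Catalytic hydrogenolysis of the fourteen benzyl ethers under neutral conditions should leave the interflavan bonds and all stereocenters untouched.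

**Compound list**

1 | 3,5-bis(benzyloxy)phenol | Oc1cc(OCc2ccccc2)cc(OCc2ccccc2)c1 | starting material
2 | allyl bromide | C=CCBr | starting material
3 | allyl 3,5-bis(benzyloxy)phenyl ether | C=CCOc1cc(OCc2ccccc2)cc(OCc2ccccc2)c1 | intermediate
4 | 2-allyl-3,5-bis(benzyloxy)phenol | C=CCc1c(O)cc(OCc2ccccc2)cc1OCc1ccccc1 | intermediate
5 | 3,4,5-tris(benzyloxy)benzoic acid | OC(=O)c1cc(OCc2ccccc2)c(OCc2ccccc2)c(OCc2ccccc2)c1 | starting material
6 | 2-allyl-3,5-bis(benzyloxy)phenyl 3,4,5-tris(benzyloxy)benzoate | C=CCc1c(OC(=O)c2cc(OCc3ccccc3)c(OCc3ccccc3)c(OCc3ccccc3)c2)cc(OCc2ccccc2)cc1OCc1ccccc1 | intermediate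
7 | 2-allyl-3,5-bis(benzyloxy)phenyl 1-[3,4,5-tris(benzyloxy)phenyl]ethenyl ether | C=CCc1c(OC(=C)c2cc(OCc3ccccc3)c(OCc3ccccc3)c(OCc3ccccc3)c2)cc(OCc2ccccc2)cc1OCc1ccccc1 | intermediate
8 | 5,7-bis(benzyloxy)-2-[3,4,5-tris(benzyloxy)phenyl]-4H-chromene | C1=C(c2cc(OCc3ccccc3)c(OCc3ccccc3)c(OCc3ccccc3)c2)Oc2cc(OCc3ccccc3)cc(OCc3ccccc3)c2C1 | intermediate
9 | [2,3-trans-5,7-bis(benzyloxy)-2-(3,4,5-tris(benzyloxy)phenyl)chroman-3-yl](isopinocampheyl)borane, boron in the place of the later 3-hydroxyl | C[C@H]1[C@H](B[C@H]3Cc4c(OCc5ccccc5)cc(OCc5ccccc5)cc4O[C@@H]3c3cc(OCc5ccccc5)c(OCc5ccccc5)c(OCc5ccccc5)c3)C[C@@H]2C[C@H]1C2(C)C | intermediate (not isolated)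
10 | (2R,3S)-5,7-bis(benzyloxy)-2-[3,4,5-tris(benzyloxy)phenyl]chroman-3-ol (penta-O-benzylgallocatechin) | c1c(OCc3ccccc3)cc(OCc3ccccc3)c2c1O[C@H](c1cc(OCc3ccccc3)c(OCc3ccccc3)c(OCc3ccccc3)c1)[C@@H](O)C2 | intermediate
11 | (2R,3S,4S)-5,7-bis(benzyloxy)-4-(2-ethoxyethoxy)-2-[3,4,5-tris(benzyloxy)phenyl]chroman-3-ol | c1c(OCc3ccccc3)cc(OCc3ccccc3)c2c1O[C@H](c1cc(OCc3ccccc3)c(OCc3ccccc3)c(OCc3ccccc3)c1)[C@@H](O)[C@H]2OCCOCC | intermediate
12 | (2R,3S,4S)-3-acetoxy-5,7-bis(benzyloxy)-4-(2-ethoxyethoxy)-2-[3,4,5-tris(benzyloxy)phenyl]chroman | c1c(OCc3ccccc3)cc(OCc3ccccc3)c2c1O[C@H](c1cc(OCc3ccccc3)c(OCc3ccccc3)c(OCc3ccccc3)c1)[C@@H](OC(C)=O)[C@H]2OCCOCC | intermediate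
13 | 3-O-acetyl-penta-O-benzylgallocatechin-(4α→8)-penta-O-benzylgallocatechin | c1c(OCc3ccccc3)cc(OCc3ccccc3)c2c1O[C@H](c1cc(OCc3ccccc3)c(OCc3ccccc3)c(OCc3ccccc3)c1)[C@@H](OC(C)=O)[C@@H]2c1c(OCc3ccccc3)cc(OCc3ccccc3)c2c1O[C@H](c1cc(OCc3ccccc3)c(OCc3ccccc3)c(OCc3ccccc3)c1)[C@@H](O)C2 | intermediate
14 | (+)-catechin, (2R,3S) | Oc1cc(O)c2c(c1)O[C@H](c1ccc(O)c(O)c1)[C@@H](O)C2 | starting material
15 | (2R,3S)-5,7-bis(benzyloxy)-2-[3,4-bis(benzyloxy)phenyl]chroman-3-ol (tetra-O-benzylcatechin) | c1c(OCc3ccccc3)cc(OCc3ccccc3)c2c1O[C@H](c1ccc(OCc3ccccc3)c(OCc3ccccc3)c1)[C@@H](O)C2 | intermediate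
16 | (2R,3S,4S)-5,7-bis(benzyloxy)-2-[3,4-bis(benzyloxy)phenyl]-4-(2-ethoxyethoxy)chroman-3-ol | c1c(OCc3ccccc3)cc(OCc3ccccc3)c2c1O[C@H](c1ccc(OCc3ccccc3)c(OCc3ccccc3)c1)[C@@H](O)[C@H]2OCCOCC | intermediate
17 | (2R,3S,4S)-3-acetoxy-5,7-bis(benzyloxy)-2-[3,4-bis(benzyloxy)phenyl]-4-(2-ethoxyethoxy)chroman | c1c(OCc3ccccc3)cc(OCc3ccccc3)c2c1O[C@H](c1ccc(OCc3ccccc3)c(OCc3ccccc3)c1)[C@@H](OC(C)=O)[C@H]2OCCOCC | intermediate
18 | protected trimer | c1c(OCc3ccccc3)cc(OCc3ccccc3)c2c1O[C@H](c1ccc(OCc3ccccc3)c(OCc3ccccc3)c1)[C@@H](OC(C)=O)[C@@H]2c1c(OCc3ccccc3)cc(OCc3ccccc3)c2c1O[C@H](c1cc(OCc3ccccc3)c(OCc3ccccc3)c(OCc3ccccc3)c1)[C@@H](OC(C)=O)[C@@H]2c1c(OCc3ccccc3)cc(OCc3ccccc3)c2c1O[C@H](c1cc(OCc3ccccc3)c(OCc3ccccc3)c(OCc3ccccc3)c1)[C@@H](O)C2 | intermediate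
19 | benzylated trimer | c1c(OCc3ccccc3)cc(OCc3ccccc3)c2c1O[C@H](c1ccc(OCc3ccccc3)c(OCc3ccccc3)c1)[C@@H](O)[C@@H]2c1c(OCc3ccccc3)cc(OCc3ccccc3)c2c1O[C@H](c1cc(OCc3ccccc3)c(OCc3ccccc3)c(OCc3ccccc3)c1)[C@@H](O)[C@@H]2c1c(OCc3ccccc3)cc(OCc3ccccc3)c2c1O[C@H](c1cc(OCc3ccccc3)c(OCc3ccccc3)c(OCc3ccccc3)c1)[C@@H](O)C2 | intermediate
20 | CNP0188605.2 | Oc1cc(O)c2c(c1)O[C@H](c1ccc(O)c(O)c1)[C@@H](O)[C@@H]2c1c(O)cc(O)c2c1O[C@H](c1cc(O)c(O)c(O)c1)[C@@H](O)[C@@H]2c1c(O)cc(O)c2c1O[C@H](c1cc(O)c(O)c(O)c1)[C@@H](O)C2 | target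

**Step count and risks**

Total: 15 steps. Longest linear sequence: 12 steps (steps 1–9, 13, 14, 15); steps 10–12 form the three-step catechin branch.

Steps most likely to fail:

Step 5 (ring closure). The allyl group may isomerize to a propenyl group before cyclization, so that metathesis contracts to a benzofuran; the hindered 1,1-disubstituted enol ether may also react too slowly and the catalyst decompose. Fallback, from 6 back to 8: Lemieux–Johnson cleavage of the allyl group of ester 6 (OsO4 cat., NaIO4, 2,6-lutidine, dioxane–water) should give 2-(2-oxoethyl)-3,5-bis(benzyloxy)phenyl 3,4,5-tris(benzyloxy)benzoate F1. Intramolecular McMurry-type ester–aldehyde reductive coupling of F1 with low-valent titanium (TiCl3, Zn–Cu couple, DME, reflux, slow addition) then closes the same C2=C3 bond and returns chromene 8.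

Step 6 (hydroboration). Facial discrimination by the chiral borane may be incomplete on this 2-aryl enol ether, and the bulky reagent may add slowly, leaving time for double-bond migration to the 2H-chromene. Fallback, from 8 back to 10: hydroboration with BH3·SMe2 (THF, 0 °C) and NaOH/H2O2 oxidation should give the racemic trans alcohol, that is 10 together with its (2S,3R) enantiomer F2. Preparative chromatography on a chiral stationary phase (amylose tris(3,5-dimethylphenylcarbamate)) then separates 10 from F2, replacing reagent control by resolution.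

Step 13 (second coupling). The catechin cation may attack a C6 position of the dimer instead of the free C8, and the product, itself nucleophilic, may condense further. Fallback, from 12 back to 18, using orthogonal activation so that every coupling uses a monomeric nucleophile: treatment of 12 with 2,6-dimethylbenzenethiol and BF3·OEt2 (CH2Cl2, −78 °C) should give the 4-(2,6-dimethylphenylthio) acetate F3 (drawn 3,4-trans; either C4 epimer serves). F3 is used as the nucleophile toward 17 under hard activation (TMSOTf, CH2Cl2, −78 °C), which should leave the sulfide untouched and give the catechin-(4α→8)-gallocatechin 4-sulfide F4. Thiophilic activation of F4 (AgBF4, CH2Cl2, −40 °C) in the presence of 10 then forms the middle C4–bottom C8 bond and gives 18; dimer 13 is not needed on this path.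

**Further compounds**

F1 | step 5 | 2-(2-oxoethyl)-3,5-bis(benzyloxy)phenyl 3,4,5-tris(benzyloxy)benzoate | O=CCc1c(OC(=O)c2cc(OCc3ccccc3)c(OCc3ccccc3)c(OCc3ccccc3)c2)cc(OCc2ccccc2)cc1OCc1ccccc1
F2 | step 6 | (2S,3R)-5,7-bis(benzyloxy)-2-[3,4,5-tris(benzyloxy)phenyl]chroman-3-ol (enantiomer of 10) | c1c(OCc3ccccc3)cc(OCc3ccccc3)c2c1O[C@@H](c1cc(OCc3ccccc3)c(OCc3ccccc3)c(OCc3ccccc3)c1)[C@H](O)C2
F3 | step 13 | 3-O-acetyl-penta-O-benzyl-4α-(2,6-dimethylphenylthio)gallocatechin | c1c(OCc3ccccc3)cc(OCc3ccccc3)c2c1O[C@H](c1cc(OCc3ccccc3)c(OCc3ccccc3)c(OCc3ccccc3)c1)[C@@H](OC(C)=O)[C@@H]2Sc1c(C)cccc1C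
F4 | step 13 | 3-O-acetyl-tetra-O-benzylcatechin-(4α→8)-3-O-acetyl-penta-O-benzyl-4α-(2,6-dimethylphenylthio)gallocatechin | c1c(OCc3ccccc3)cc(OCc3ccccc3)c2c1O[C@H](c1ccc(OCc3ccccc3)c(OCc3ccccc3)c1)[C@@H](OC(C)=O)[C@@H]2c1c(OCc3ccccc3)cc(OCc3ccccc3)c2c1O[C@H](c1cc(OCc3ccccc3)c(OCc3ccccc3)c(OCc3ccccc3)c1)[C@@H](OC(C)=O)[C@@H]2Sc1c(C)cccc1C
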